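**Remark on numbering:** ring atoms of 15 and 16 are C1 (carbinol carbon bearing C7H2O), C2 (C=O), C3 (CH2), C4, C5, C6. Open-chain compounds 8–13 are numbered as hept-2-uloses (C1 = CH2O end, C2 = carbinol/ketone carbon, C7 = the added carbon). Glycoside 2 is made in step 1 although it can also be bought.

## Analysis of the target

Target 16 is a monocyclic, fully functionalised cyclohexanone: C1 is a tertiary carbinol carrying the benzoyloxymethyl carbon C7, C2 is the ketone, C3 a methylene, C4 a CHOH, C5 a CHOBz and C6 a CHOH. It has four stereocentres: the contiguous triad C4/C5/C6 (O4 and O5 cis, O5 and O6 trans) and the quaternary C1, whose hydroxyl is cis to O6 and whose C7 branch is trans to it. In the chair with O5, O6 and C7 equatorial, O4 and the C1 hydroxyl are axial; this is the shape of a D-mannopyranose in which the ring oxygen has become the C2 carbonyl, H-5 a hydroxyl and the anomeric carbon the C3 methylene. The molecule is base-sensitive: C4–O is β to the ketone (E1cB to a cyclohexenone), the tertiary α-ketol can undergo retro-benzoin or α-ketol shift, and both benzoates neighbour free hydroxyls (acyl migration), so the last steps must be neutral. The hard points are to place benzoates on O5 and O7 only, among five oxygens of which three are contiguous secondary ones, and to build the quaternary C1 next to a ketone. The strategy rests on C1(OH)–C2(=O): this α-ketol is the retron of a crossed aldehyde–ketone benzoin reaction, so forming the single bond C1–C2 from a C2 aldehyde (acyl anion) and a C1 ketone closes the ring and creates C1; because C3 is a methylene, the aldehyde has no α-leaving group. The remaining chain C7–C1–C6–C5–C4–C3 is a hexose whose D-arabino triad is that of D-fructose (C3–C5) and, read from the other end, of D-mannose (C4–C2); the aldose is the better fit, because its anomeric carbon is the carbon (C3) that must be extended by the missing carbon C2, and its ring oxygen marks the carbinol (C1) that becomes the ketone.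

## Retrosynthetic reasoning

**16 ⇒ 15.** The two O–CH2Ph bonds at O4 and O6 are cut last. Benzyl ethers come off by hydrogenolysis under neutral conditions, which the ketone, the α-ketol and both benzoates should tolerate. No acylation is then needed after the ring exists, so the free hydroxyls next to the benzoates never meet base.

**15 ⇒ 13 (through 14).** The ring bond C1–C2 is cut. It is the only ring bond with oxygen on both carbons in a 1,2-relationship, and cutting it gives an open chain in which C4, C5 and C6 are untouched sugar stereocentres and C1 is a plain ketone. Cuts at C2–C3 or C3–C4 (aldol type) would require the quaternary centre to be made beforehand. Umpolung fixes the regiochemistry: only the aldehyde of 13 can become the enaminol 14, so the carbonyl must end at C2 and the carbinol at C1. The forward reaction has to close the ring faster than either carbonyl enolises and has to select one face of the ketone.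

**13 ⇒ 12 ⇒ 11 ⇒ 10.** The aldehyde is carried as its dimethyl acetal, and the two benzoates are traced back to the 1,4-diol 11 and from there to the bis-PMB ether 10. Esters cannot pass through the basic chain extension: an aldehyde with a β-acyloxy group would eliminate, and an acyl group would migrate to the hydroxyl freed on ring opening. The future benzoate positions therefore carry oxidatively removable ethers until the carbon skeleton is complete; the acetal keeps the aldehyde out of the way of oxidative cleavage and acylation.

**10 ⇒ 9 ⇒ 8 ⇒ 7.** The C6=C7 bond of an enol ether is cut by a Wittig methoxymethylenation, which leads back to lactol 7. This single operation adds the missing carbon at the former anomeric carbon and opens the pyranose, so that the former ring oxygen appears as the only free hydroxyl of 8. Oxidation of that hydroxyl gives the ketone of 9, and no separate masking of the ketone is needed. A 2-ketose of the same triad would lock either C6 or O5 in its ring and would need several extra steps to mask and unmask the ketone.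

**7 ⇒ 5 ⇒ 4 ⇒ 2 ⇒ 1.** The ether pattern of 7 is cut back to glycoside 2 and to 1. In 2 the cis-2,3-diol and the primary hydroxyl allow one tin-mediated bis-alkylation to place PMB on O3 and O6 (the later benzoate sites); the remaining O2 and O4 take the benzyl groups (the later free hydroxyls). The allyl glycoside is chosen so that the anomeric position can be freed without acid strong enough to touch the PMB ethers.

## Alternatives that were turned down

**Alternative 1:** The ring is not disconnected; the cis C4–O/C5–O pair is traced back to an arene, bromobenzene A2, which whole cells expressing toluene dioxygenase would convert into (1S,2S)-3-bromocyclohexa-3,5-diene-1,2-diol A1 by cis-dihydroxylation of one π bond.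
- For it: one fermentation step from an achiral commodity gives an enantiopure carbocycle with two of the four stereocentres, with no protecting-group prelude and no ring closure. On steps to the first chiral carbocycle it is clearly stronger than the sugar route.
- Against it: A1 carries only the C4/C5 pair. The bromine sits on the carbon that becomes C6, which needs oxygen, whereas C1 needs a hydroxyl and the C7 branch on a diene carbon without a handle. The C2 ketone/C3 methylene pattern must be carved out of the second double bond by separate oxidations and a reduction. The two hydroxyls of the cis-diol must also be told apart so that only O5 is benzoylated.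
- Comparison: what is saved at the start would be spent on regio- and stereocontrolled functionalisation of four sp2 carbons. The chosen route spends its steps on routine protecting-group chemistry and then creates the whole C1–C2 pattern in one bond formation.

**Alternative 2:** The aldol bond C3–C4 of the β-hydroxy ketone is cut back to a pyranoside with an exocyclic enol ether, methyl 2-O-benzoyl-4-C-(benzoyloxymethyl)-6-deoxy-3,4-O-isopropylidene-D-arabino-hex-5-enopyranoside A4. In a Ferrier carbocyclisation, mercury-mediated hydration would open A4 to a keto aldehyde whose enolate at C3 adds to the C4 aldehyde, giving the 1,6-O-isopropylidene acetal A3 of 16.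
- For it: the C2=O/C3H2/C4–OH unit is exactly the Ferrier retron, so this cut fits the target at least as well as the benzoin retron. The ring closure is among the most reliable carbocyclisations of sugars, and it is stronger than the chosen key step on that point. Both benzoates are in place and only an acetonide has to fall afterwards.
- Against it: the quaternary centre must be built on the sugar beforehand, by branching a 4-ulose with control of a tertiary centre, in an altro-type C2/C3 pattern that has to be made from a common hexose by inversion. The C4 carbinol is a new centre set only in the cyclisation. The β-hydroxy ketone forms under aqueous acidic mercuric conditions, where dehydration to the enone and loss of the acetonide compete.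
- Comparison: the benzoin route forms the quaternary centre in the ring closure itself from an unbranched common sugar and uses no heavy metal; A4 would take more steps than 13.

**Alternative 3:** C5–C6 (aldol) and C1–C2 (nitroaldol) are cut. A class I aldolase of the FSA type would join dihydroxyacetone A6 to (R)-2-hydroxy-4-nitrobutanal A7, and the nitronate of the adduct would add to the C1 ketone, giving 1-(hydroxymethyl)-6-nitrocyclohexane-1,2,3,4-tetrol A5.
- For it: two C–C bonds, the ring and the C5/C6 centres arise in water without a protecting group. This is by far the shortest way to the skeleton and stronger than the chosen strategy in step and atom economy.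
- Against it: A5 is a pentol and the target needs benzoates on exactly O5 and O7. O7 is easy, but O5 lies between O4 and O6, so the protecting-group work avoided before the key step returns after it. The nitro group must then become the C2 ketone by a Nef reaction next to a tertiary β-hydroxyl, where base promotes the retro-nitroaldol reaction and reopens the ring. The C1 configuration rests on a reversible nitroaldol equilibrium, and A7 is itself a non-trivial chiral aldehyde.
- Comparison: the chosen route is longer but reaches the ring with the oxidation state and the acylation pattern already correct.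

Key step: step 11

## Route

Step 1
Reactants: 1 D-mannose
Product: 2 allyl α-D-mannopyranoside
Conditions: allyl alcohol (solvent), Amberlite IR-120 (H+), 80 °C
Reagents that add atoms: allyl alcohol, C=CCO
Why: Fischer glycosidation under thermodynamic control; the anomeric effect, reinforced by the axial 2-OH, should favour the α-pyranoside, and the anomeric configuration is lost again in step 4.

Step 2
Reactants: 2 allyl α-D-mannopyranoside
Product: 4 allyl 3,6-di-O-(4-methoxybenzyl)-α-D-mannopyranoside, via 2,3:4,6-bis-O-(dibutylstannylene) acetal 3 (not isolated)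
Conditions: Bu2SnO (2.2 equiv), MeOH, reflux, evaporate; PMBCl (2.6 equiv), Bu4NI, toluene, 80 °C
Reagents that add atoms: 4-methoxybenzyl chloride, COc1ccc(CCl)cc1
Why: Stannylene-mediated regioselective alkylation; tin activates the equatorial O3 of the cis-2,3-diol and the primary O6, the established outcome for α-mannopyranosides, which marks the two future benzoate positions in one step.

Step 3
Reactants: 4 allyl 3,6-di-O-(4-methoxybenzyl)-α-D-mannopyranoside
Product: 5 allyl 2,4-di-O-benzyl-3,6-di-O-(4-methoxybenzyl)-α-D-mannopyranoside
Conditions: NaH, BnBr, Bu4NI (cat.), DMF, 0 °C to rt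
Reagents that add atoms: benzyl bromide, BrCc1ccccc1
Why: Williamson etherification of the two remaining secondary hydroxyls; all groups present are base-stable ethers or acetals.

Step 4
Reactants: 5 allyl 2,4-di-O-benzyl-3,6-di-O-(4-methoxybenzyl)-α-D-mannopyranoside
Product: 7 2,4-di-O-benzyl-3,6-di-O-(4-methoxybenzyl)-D-mannopyranose, via prop-1-enyl glycoside 6 (not isolated)
Conditions: [Ir(cod)(PMePh2)2]PF6 (2 mol %, H2-activated), THF, rt; then 0.1 M HCl, acetone–H2O, 40 °C
Reagents that add atoms: none
Why: Iridium-catalysed allyl-to-propenyl isomerisation followed by hydrolysis of the resulting enol ether; the anomeric position is freed under acid too weak to cleave the PMB ethers.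

Step 5
Reactants: 7 2,4-di-O-benzyl-3,6-di-O-(4-methoxybenzyl)-D-mannopyranose
Product: 8 (E/Z)-3,5-di-O-benzyl-2-deoxy-4,7-di-O-(4-methoxybenzyl)-1-O-methyl-D-manno-hept-1-enitol (free 6-OH)
Conditions: Ph3P(CH2OMe)Cl (4 equiv), t-BuOK (3.8 equiv), THF, 0 °C; then 7, 0 to 40 °C
Reagents that add atoms: (methoxymethyl)triphenylphosphonium chloride, [Cl-].COC[P+](c1ccccc1)(c1ccccc1)c1ccccc1
Why: Wittig methoxymethylenation of the open-chain aldehyde tautomer of the lactol, a known reaction of ether-protected aldose lactols; it adds the missing carbon and opens the ring, so that the former ring oxygen appears as the only free hydroxyl, and no stereocentre is formed or broken.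

Step 6
Reactants: 8 hydroxy enol ether
Product: 9 (E/Z)-3,5-di-O-benzyl-6-deoxy-1,4-di-O-(4-methoxybenzyl)-7-O-methyl-D-arabino-hept-6-en-2-ulose
Conditions: Dess–Martin periodinane, NaHCO3, CH2Cl2, 0 °C to rt
Reagents that add atoms: none
Why: Dess–Martin oxidation of the single secondary alcohol to the ketone; the bicarbonate buffer should keep the enol ether intact.

Step 7
Reactants: 9 keto enol ether
Product: 10 3,5-di-O-benzyl-6-deoxy-1,4-di-O-(4-methoxybenzyl)-D-arabino-hept-2-ulos-7-al dimethyl acetal
Conditions: MeOH, PPTS (10 mol %), rt
Reagents that add atoms: methanol, CO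
Why: Acid-catalysed addition of methanol to the enol ether (acetal formation); both alkene isomers converge, and the hindered ketone should give at most a reversible hemiketal.

Step 8
Reactants: 10 keto acetal
Product: 11 3,5-di-O-benzyl-6-deoxy-D-arabino-hept-2-ulos-7-al dimethyl acetal (free 1-OH and 4-OH)
Conditions: DDQ (2.6 equiv), CH2Cl2–pH 7 phosphate buffer (10:1), 0 °C to rt
Reagents that add atoms: none
Why: Oxidative cleavage of both PMB ethers by DDQ, to which benzyl ethers, ketone and acetal should be inert; the buffer is there to stop the freed 4-OH from exchanging into the acetal.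

Step 9
Reactants: 11 keto acetal diol
Product: 12 1,4-di-O-benzoyl-3,5-di-O-benzyl-6-deoxy-D-arabino-hept-2-ulos-7-al dimethyl acetal
Conditions: BzCl (2.5 equiv), pyridine, DMAP (cat.), CH2Cl2, 0 °C
Reagents that add atoms: benzoyl chloride, O=C(Cl)c1ccccc1
Why: Acylation of the only two free hydroxyls (one primary, one secondary) under weakly basic conditions at low temperature, chosen to avoid enolisation of the ketone.

Step 10
Reactants: 12 dibenzoate acetal
Product: 13 1,4-di-O-benzoyl-3,5-di-O-benzyl-6-deoxy-D-arabino-hept-2-ulos-7-al
Conditions: TFA–H2O (9:1), CH2Cl2, 0 °C; NaHCO3 wash; used crude at once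
Reagents that add atoms: water, O
Why: Acid hydrolysis of the dimethyl acetal; esters, benzyl ethers and the ketone should be stable, and the β-benzyloxy aldehyde is never exposed to base before the key step.

Step 11
Reactants: 13 keto aldehyde
Product: 15 [(1S,2S,3R,4R)-3-(benzoyloxy)-2,4-bis(benzyloxy)-1-hydroxy-6-oxocyclohexyl]methyl benzoate, via Breslow enaminol 14 (not isolated)
Conditions: 2-(pentafluorophenyl)-6,7-dihydro-5H-pyrrolo[2,1-c][1,2,4]triazol-2-ium tetrafluoroborate (20 mol %), Et3N (20 mol %), CH2Cl2 (0.03 M), rt, Ar; AcOH quench
Reagents that add atoms: none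
Why: The triazolylidene released from the salt adds to the aldehyde carbon (ring C2) of 13 and proton transfer gives the nucleophilic enaminol 14, an acyl-anion equivalent. Its carbon attacks the C1 ketone in a 6-exo-trig closure and collapse of the adduct releases the carbene and leaves C2 as the ketone; the closest known reaction type is the NHC-catalysed intramolecular crossed aldehyde–ketone benzoin reaction to six-membered tertiary α-ketols, which has also been run on benzyl-protected keto aldehydes derived from sugars. Chemoselectivity is inherent, since only the aldehyde can be converted into 14, so the carbinol must end at C1 and the carbonyl at C2. Because ring C3 is a methylene group, 14 has no α-leaving group and the elimination–acylation channel of α-alkoxy aldehydes is closed. The new centre C1 is set by the substrate: in a chair-like transition state the C5 benzoate and the C6 benzyloxy group are equatorial, the C6–O bond lies anti to the forming C1–C2 bond (polar Felkin–Anh arrangement) and the large C7H2OBz group takes the equatorial site, which puts the carbonyl oxygen axial and the hydroxyl cis to O6. This is also expected to be the more stable C1 epimer, so the reversibility of the benzoin step should work in the same direction. The step needs ring closure to outrun enolisation of the ketone (epimerisation at C6, E1cB loss of the C5 benzoate) and of the aldehyde (loss of the C4 benzyloxy group); the weak amine base, the acidic pentafluorophenyl triazolium salt, high dilution and the doubly α-oxygenated, hence electrophilic, ketone are chosen to secure it.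

Step 12
Reactants: 15 O4,O6-dibenzyl ether of the target
Product: 16 [(1S,2S,3R,4R)-3-(benzoyloxy)-1,2,4-trihydroxy-6-oxocyclohexyl]methyl benzoate (CNP0127041.1)
Conditions: H2 (1 atm), Pd(OH)2/C, EtOAc, rt
Reagents that add atoms: none
Why: Hydrogenolysis of the two benzyl ethers under neutral conditions; benzoates and the saturated ketone should be unaffected, and the absence of base should prevent acyl migration and β-elimination.

## Compound list

1 | D-mannose (pyranose form) | OC[C@H]1OC(O)[C@@H](O)[C@@H](O)[C@@H]1O | starting material
2 | allyl α-D-mannopyranoside | OC[C@H]1O[C@H](OCC=C)[C@@H](O)[C@@H](O)[C@@H]1O | intermediate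
3 | allyl 2,3:4,6-bis-O-(dibutylstannylene)-α-D-mannopyranoside (written as monomer) | C=CCO[C@H]1O[C@@H]2CO[Sn](CCCC)(CCCC)O[C@H]2[C@@H]2O[Sn](CCCC)(CCCC)O[C@H]12 | intermediate (not isolated)
4 | allyl 3,6-di-O-(4-methoxybenzyl)-α-D-mannopyranoside | COc1ccc(COC[C@H]2O[C@H](OCC=C)[C@@H](O)[C@@H](OCc3ccc(OC)cc3)[C@@H]2O)cc1 | intermediate
5 | allyl 2,4-di-O-benzyl-3,6-di-O-(4-methoxybenzyl)-α-D-mannopyranoside | COc1ccc(COC[C@H]2O[C@H](OCC=C)[C@@H](OCc3ccccc3)[C@@H](OCc3ccc(OC)cc3)[C@@H]2OCc2ccccc2)cc1 | intermediate
6 | prop-1-enyl 2,4-di-O-benzyl-3,6-di-O-(4-methoxybenzyl)-α-D-mannopyranoside | COc1ccc(COC[C@H]2O[C@H](OC=CC)[C@@H](OCc3ccccc3)[C@@H](OCc3ccc(OC)cc3)[C@@H]2OCc2ccccc2)cc1 | intermediate (not isolated)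
7 | 2,4-di-O-benzyl-3,6-di-O-(4-methoxybenzyl)-D-mannopyranose (anomeric mixture) | COc1ccc(COC[C@H]2OC(O)[C@@H](OCc3ccccc3)[C@@H](OCc3ccc(OC)cc3)[C@@H]2OCc2ccccc2)cc1 | intermediate
8 | (E/Z)-3,5-di-O-benzyl-2-deoxy-4,7-di-O-(4-methoxybenzyl)-1-O-methyl-D-manno-hept-1-enitol | COC=C[C@@H](OCc1ccccc1)[C@@H](OCc1ccc(OC)cc1)[C@H](OCc1ccccc1)[C@H](O)COCc1ccc(OC)cc1 | intermediate
9 | (E/Z)-3,5-di-O-benzyl-6-deoxy-1,4-di-O-(4-methoxybenzyl)-7-O-methyl-D-arabino-hept-6-en-2-ulose | COC=C[C@@H](OCc1ccccc1)[C@@H](OCc1ccc(OC)cc1)[C@H](OCc1ccccc1)C(=O)COCc1ccc(OC)cc1 | intermediate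
10 | 3,5-di-O-benzyl-6-deoxy-1,4-di-O-(4-methoxybenzyl)-D-arabino-hept-2-ulos-7-al dimethyl acetal | COC(OC)C[C@@H](OCc1ccccc1)[C@@H](OCc1ccc(OC)cc1)[C@H](OCc1ccccc1)C(=O)COCc1ccc(OC)cc1 | intermediate
11 | 3,5-di-O-benzyl-6-deoxy-D-arabino-hept-2-ulos-7-al dimethyl acetal | COC(OC)C[C@@H](OCc1ccccc1)[C@@H](O)[C@H](OCc1ccccc1)C(=O)CO | intermediate
12 | 1,4-di-O-benzoyl-3,5-di-O-benzyl-6-deoxy-D-arabino-hept-2-ulos-7-al dimethyl acetal | COC(OC)C[C@@H](OCc1ccccc1)[C@@H](OC(=O)c1ccccc1)[C@H](OCc1ccccc1)C(=O)COC(=O)c1ccccc1 | intermediate
13 | 1,4-di-O-benzoyl-3,5-di-O-benzyl-6-deoxy-D-arabino-hept-2-ulos-7-al (precursor of the key step) | O=CC[C@@H](OCc1ccccc1)[C@@H](OC(=O)c1ccccc1)[C@H](OCc1ccccc1)C(=O)COC(=O)c1ccccc1 | intermediate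
14 | Breslow enaminol of 13 (C7 bound to the 2-(pentafluorophenyl)pyrrolotriazol-3-ylidene) | OC(C[C@@H](OCc1ccccc1)[C@@H](OC(=O)c1ccccc1)[C@H](OCc1ccccc1)C(=O)COC(=O)c1ccccc1)=C1N(c2c(F)c(F)c(F)c(F)c2F)N=C2CCCN12 | intermediate (not isolated)
15 | [(1S,2S,3R,4R)-3-(benzoyloxy)-2,4-bis(benzyloxy)-1-hydroxy-6-oxocyclohexyl]methyl benzoate (product of the key step) | O=C(OC[C@@]1(O)C(=O)C[C@@H](OCc2ccccc2)[C@@H](OC(=O)c2ccccc2)[C@@H]1OCc1ccccc1)c1ccccc1 | intermediate
16 | [(1S,2S,3R,4R)-3-(benzoyloxy)-1,2,4-trihydroxy-6-oxocyclohexyl]methyl benzoate | O=C(OC[C@@]1(O)C(=O)C[C@@H](O)[C@@H](OC(=O)c2ccccc2)[C@@H]1O)c1ccccc1 | target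

## Step count and least certain steps

Total: 12 steps. Longest linear sequence: 12 steps (1 to 16; the route is fully linear).

**Step 11 (key step).** The most likely failure is that enolisation outruns formation of 14 from an aliphatic aldehyde. Enolisation of the ketone towards C6 (ring numbering) would erode that centre or expel the C5 benzoate by E1cB; enolisation of the aldehyde would expel the C4 benzyloxy group. The second uncertainty is the facial ratio at C1, because the preferred chair carries an axial C4 benzyloxy group. The fallback installs the benzoates after ring closure. It sets out from 10: hydrolysis of the acetal (conditions of step 10) would give 3,5-di-O-benzyl-6-deoxy-1,4-di-O-(4-methoxybenzyl)-D-arabino-hept-2-ulos-7-al F1, which has only ether groups β to both carbonyls. Carbene-catalysed closure as in step 11 would give the corresponding bis-PMB α-ketol F2. DDQ would then free the primary C7 and the secondary C5 hydroxyl to give the 4,6-di-O-benzyl triol F3. Benzoylation (BzCl, pyridine, 0 °C), to which the tertiary C1 hydroxyl is inert, would return to 15. If the facial ratio is the problem, both enantiomers of an aminoindanol-derived triazolium salt can be tried in either sequence.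

**Step 5.** The most likely failure is low conversion of the lactol (little open-chain aldehyde present), with the strongly basic ylide then causing β-elimination of the C3 PMB ether or epimerisation at C2 of the aldehydo form. The fallback masks the aldehyde as an alkene. It sets out from 7 and rejoins at 13:
- Methylenation with Ph3P=CH2, the best-documented Wittig reaction of tetra-O-alkyl hexopyranoses, would give 3,5-di-O-benzyl-1,2-dideoxy-4,7-di-O-(4-methoxybenzyl)-D-manno-hept-1-enitol F4.
- Dess–Martin oxidation would give the keto alkene 3,5-di-O-benzyl-6,7-dideoxy-1,4-di-O-(4-methoxybenzyl)-D-arabino-hept-6-en-2-ulose F5.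
- DDQ would give the diol 3,5-di-O-benzyl-6,7-dideoxy-D-arabino-hept-6-en-2-ulose F6.
- Benzoylation would give 1,4-di-O-benzoyl-3,5-di-O-benzyl-6,7-dideoxy-D-arabino-hept-6-en-2-ulose F7.
- Rhodium-catalysed hydroboration selective for the terminal alkene (catecholborane, RhCl(PPh3)3; NaBO3) would give the primary alcohol 1,4-di-O-benzoyl-3,5-di-O-benzyl-6-deoxy-D-arabino-hept-2-ulose F8.
- Dess–Martin oxidation of F8 would give 13 under neutral conditions.

**Step 2.** The most likely failure is incomplete regiocontrol in the double alkylation (3-mono ether and 2,6-di-ether beside the 3,6-di-ether), which would make the separation inefficient. The fallback differentiates the positions one at a time. It sets out from 2 and rejoins at 5: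
- Benzaldehyde dimethyl acetal with CSA would give allyl 4,6-O-benzylidene-α-D-mannopyranoside F9.
- Stannylene-mediated alkylation at the single remaining site (Bu2SnO; PMBCl, CsF) would give allyl 4,6-O-benzylidene-3-O-(4-methoxybenzyl)-α-D-mannopyranoside F10.
- NaH/BnBr would give allyl 2-O-benzyl-4,6-O-benzylidene-3-O-(4-methoxybenzyl)-α-D-mannopyranoside F11.
- Regioselective reductive opening of the acetal (Et3SiH, PhBCl2, CH2Cl2, −78 °C) would give allyl 2,4-di-O-benzyl-3-O-(4-methoxybenzyl)-α-D-mannopyranoside F12 with a free 6-OH.
- NaH/PMBCl would give 5.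

## Further compounds

F1 | step 11 | 3,5-di-O-benzyl-6-deoxy-1,4-di-O-(4-methoxybenzyl)-D-arabino-hept-2-ulos-7-al | O=CC[C@@H](OCc1ccccc1)[C@@H](OCc1ccc(OC)cc1)[C@H](OCc1ccccc1)C(=O)COCc1ccc(OC)cc1
F2 | step 11 | bis-PMB α-ketol (15 with 4-methoxybenzyl in place of both benzoyl groups) | COc1ccc(COC[C@@]2(O)C(=O)C[C@@H](OCc3ccccc3)[C@@H](OCc3ccc(OC)cc3)[C@@H]2OCc2ccccc2)cc1
F3 | step 11 | 4,6-di-O-benzyl triol (15 without both benzoyl groups) | OC[C@@]1(O)C(=O)C[C@@H](OCc2ccccc2)[C@@H](O)[C@@H]1OCc1ccccc1
F4 | step 5 | 3,5-di-O-benzyl-1,2-dideoxy-4,7-di-O-(4-methoxybenzyl)-D-manno-hept-1-enitol | C=C[C@@H](OCc1ccccc1)[C@@H](OCc1ccc(OC)cc1)[C@H](OCc1ccccc1)[C@H](O)COCc1ccc(OC)cc1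
F5 | step 5 | 3,5-di-O-benzyl-6,7-dideoxy-1,4-di-O-(4-methoxybenzyl)-D-arabino-hept-6-en-2-ulose | C=C[C@@H](OCc1ccccc1)[C@@H](OCc1ccc(OC)cc1)[C@H](OCc1ccccc1)C(=O)COCc1ccc(OC)cc1
F6 | step 5 | 3,5-di-O-benzyl-6,7-dideoxy-D-arabino-hept-6-en-2-ulose | C=C[C@@H](OCc1ccccc1)[C@@H](O)[C@H](OCc1ccccc1)C(=O)CO
F7 | step 5 | 1,4-di-O-benzoyl-3,5-di-O-benzyl-6,7-dideoxy-D-arabino-hept-6-en-2-ulose | C=C[C@@H](OCc1ccccc1)[C@@H](OC(=O)c1ccccc1)[C@H](OCc1ccccc1)C(=O)COC(=O)c1ccccc1
F8 | step 5 | 1,4-di-O-benzoyl-3,5-di-O-benzyl-6-deoxy-D-arabino-hept-2-ulose | OCC[C@@H](OCc1ccccc1)[C@@H](OC(=O)c1ccccc1)[C@H](OCc1ccccc1)C(=O)COC(=O)c1ccccc1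
F9 | step 2 | allyl 4,6-O-[(R)-benzylidene]-α-D-mannopyranoside | C=CCO[C@H]1O[C@@H]2CO[C@@H](c3ccccc3)O[C@H]2[C@H](O)[C@@H]1O
F10 | step 2 | allyl 4,6-O-[(R)-benzylidene]-3-O-(4-methoxybenzyl)-α-D-mannopyranoside | C=CCO[C@H]1O[C@@H]2CO[C@@H](c3ccccc3)O[C@H]2[C@H](OCc2ccc(OC)cc2)[C@@H]1O
F11 | step 2 | allyl 2-O-benzyl-4,6-O-[(R)-benzylidene]-3-O-(4-methoxybenzyl)-α-D-mannopyranoside | C=CCO[C@H]1O[C@@H]2CO[C@@H](c3ccccc3)O[C@H]2[C@H](OCc2ccc(OC)cc2)[C@@H]1OCc1ccccc1
F12 | step 2 | allyl 2,4-di-O-benzyl-3-O-(4-methoxybenzyl)-α-D-mannopyranoside | OC[C@H]1O[C@H](OCC=C)[C@@H](OCc2ccccc2)[C@@H](OCc2ccc(OC)cc2)[C@@H]1OCc1ccccc1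
A1 | alternative 1 | (1S,2S)-3-bromocyclohexa-3,5-diene-1,2-diol | C1=C(Br)[C@@H](O)[C@@H](O)C=C1
A2 | alternative 1 | bromobenzene | Brc1ccccc1
A3 | alternative 2 | 1,6-O-isopropylidene acetal of 16 | O=C(OC[C@@]1(OC(C)(C)O2)C(=O)C[C@@H](O)[C@@H](OC(=O)c3ccccc3)[C@@H]12)c1ccccc1
A4 | alternative 2 | methyl 2-O-benzoyl-4-C-(benzoyloxymethyl)-6-deoxy-3,4-O-isopropylidene-D-arabino-hex-5-enopyranoside (anomeric configuration immaterial) | C=C1OC(OC)[C@@H](OC(=O)c2ccccc2)[C@@H]2OC(C)(C)O[C@]12COC(=O)c1ccccc1
A5 | alternative 3 | 1-(hydroxymethyl)-6-nitrocyclohexane-1,2,3,4-tetrol (configuration as drawn; nitro equatorial) | OC[C@@]1(O)[C@H]([N+](=O)[O-])C[C@@H](O)[C@@H](O)[C@@H]1O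
A6 | alternative 3 | dihydroxyacetone | OCC(=O)CO
A7 | alternative 3 | (R)-2-hydroxy-4-nitrobutanal | O=C[C@H](O)CC[N+](=O)[O-]
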